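**Retrosynthetic overview**

- The strategy rests on the C4–O–C1' link of the mixed methyl aryl ketal (C4 of the cyclohexenone ring, between C3(OMe)= and C5H2; C1' of the 2-allyl-4,5-dimethoxyphenyl ring). It is the oxygen-inserted isomer of a C4–C1' bond, so the target is traced to the tertiary benzylic hydroperoxide carrying the aryl group on C4 (aryl shift from C4 to oxygen, methanol capture).
- The hydroperoxide is traced to the silyl-protected tertiary carbinol (perhydrolysis), and the C6 allyl stereocentre to a palladium-catalysed decarboxylative asymmetric allylation of an allyl enol carbonate.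
- The enol carbonate is traced to a quinol silyl ether: copper hydride reduction of the C5=C6 enone, preceded by 1,2-addition of the aryllithium from brominated methyl eugenol to the carbonyl of 2-methoxy-1,4-benzoquinone that flanks the methoxy carbon.
- No ring is formed in the route: the arene is that of methyl eugenol and the carbocycle is that of the quinone.

Key step: step 7

Assumption: the (R,R)-ligand is written in step 5 by analogy with six-membered vinylogous-ester enol carbonates; if a model allylation shows the opposite sense of induction, the (S,S)-ligand is used instead.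

Locants throughout are those of the cyclohexenone (C1 carbonyl, C2=C3(OMe), C4 aryl-bearing carbon, C5 methylene, C6 allyl-bearing carbon).

**Route**

Step 1
Reactants: 1 methyl eugenol (4-allyl-1,2-dimethoxybenzene)
Product: 2 1-allyl-2-bromo-4,5-dimethoxybenzene
Conditions: NBS, MeCN, 0 °C to rt, dark
Reagents that add atoms: N-bromosuccinimide, O=C1CCC(=O)N1Br
Why: Electrophilic aromatic bromination with NBS in a polar solvent should go to the ring position para to a methoxy group and ortho to the allyl group, the most activated unhindered site, while the monosubstituted alkene is left alone in the absence of water, light and radical initiators.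

Step 2
Reactants: 2 1-allyl-2-bromo-4,5-dimethoxybenzene; 3 2-methoxy-1,4-benzoquinone
Product: 6 rac-4-(2-allyl-4,5-dimethoxyphenyl)-3-methoxy-4-(trimethylsilyloxy)cyclohexa-2,5-dien-1-one, via aryllithium 4 (not isolated), via lithium alkoxide 5 (not isolated)
Conditions: n-BuLi, THF, −78 °C; cannulate into 3, THF, −78 °C; TMSCl, −78 to 0 °C
Reagents that add atoms: chlorotrimethylsilane, C[Si](C)(C)Cl
Why: Bromine–lithium exchange followed by 1,2-addition of the aryllithium should take place at the quinone carbonyl next to the methoxy-bearing carbon, because the other carbonyl is deactivated as a vinylogous ester; inverse addition at low temperature limits electron transfer and double addition, in-flask silylation masks the tertiary hydroxyl for the later enolate chemistry, and the carbinol centre is formed racemic, which is harmless because step 7 erases it.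

Step 3
Reactants: 6 rac-4-(2-allyl-4,5-dimethoxyphenyl)-3-methoxy-4-(trimethylsilyloxy)cyclohexa-2,5-dien-1-one
Product: 8 rac-4-(2-allyl-4,5-dimethoxyphenyl)-3-methoxy-4-(trimethylsilyloxy)cyclohex-2-en-1-one, via copper dienolate 7 (not isolated)
Conditions: [(Ph3P)CuH]6, degassed toluene, H2O (few equiv), rt
Reagents that add atoms: none
Why: Copper hydride conjugate reduction should deliver hydride to C5 of the unsubstituted C5=C6 enone only, since the methoxy-substituted C2=C3 enone is a deactivated vinylogous ester and the isolated allyl alkene does not react with the monovalent copper hydride, and water protonates the copper enolate at C6.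

Step 4
Reactants: 8 rac-4-(2-allyl-4,5-dimethoxyphenyl)-3-methoxy-4-(trimethylsilyloxy)cyclohex-2-en-1-one; 9 allyl chloroformate
Product: 11 rac-allyl [4-(2-allyl-4,5-dimethoxyphenyl)-5-methoxy-4-(trimethylsilyloxy)cyclohexa-1,5-dien-1-yl] carbonate, via sodium dienolate 10 (not isolated)
Conditions: NaN(SiMe3)2, TMEDA, THF, −78 °C; then 9, −78 °C
Reagents that add atoms: none
Why: Kinetic deprotonation of the vinylogous ester can only occur at C6 because C4 is fully substituted, and the sodium enolate in the presence of TMEDA should be acylated on oxygen by the chloroformate (enol carbonate formation).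

Step 5
Reactants: 11 rac-allyl [4-(2-allyl-4,5-dimethoxyphenyl)-5-methoxy-4-(trimethylsilyloxy)cyclohexa-1,5-dien-1-yl] carbonate
Product: 12 (6S)-6-allyl-4-(2-allyl-4,5-dimethoxyphenyl)-3-methoxy-4-(trimethylsilyloxy)cyclohex-2-en-1-one (both C4 epimers)
Conditions: Pd2(dba)3·CHCl3 (2.5 mol %), (R,R)-DACH-phenyl bisphosphine ligand (5.5 mol %), degassed 1,4-dioxane, rt
Reagents that add atoms: none
Why: In this decarboxylative asymmetric allylic alkylation (Tsuji–Trost type, enol carbonate variant) zerovalent palladium ionises the allyl carbonate, CO2 is lost and the enolate recombines with the π-allylpalladium cation inside the chiral ligand pocket, which should set C6 as S under catalyst control for both C4 epimers while the neutral, regiospecific enolate generation protects the new tertiary α-centre from equilibration.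

Step 6
Reactants: 12 (6S)-6-allyl-4-(2-allyl-4,5-dimethoxyphenyl)-3-methoxy-4-(trimethylsilyloxy)cyclohex-2-en-1-one
Product: 14 (6S)-6-allyl-4-(2-allyl-4,5-dimethoxyphenyl)-4-hydroperoxy-3-methoxycyclohex-2-en-1-one (both C4 epimers), via tertiary alcohol 13 (not isolated)
Conditions: 50% aq H2O2 (excess), cat. H2SO4, Et2O, 0 °C, short contact time; cold aq NaHCO3 quench
Reagents that add atoms: hydrogen peroxide, OO
Why: Dilute acid should cleave the silyl ether and then ionise the tertiary benzylic C4–O bond (SN1 perhydrolysis), the cation being stabilised by the para-methoxy group of the aryl ring and captured by the large excess of the strongly nucleophilic peroxide, with the C4 configuration of no consequence and C6 untouched at 0 °C.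

Step 7
Reactants: 14 (6S)-6-allyl-4-(2-allyl-4,5-dimethoxyphenyl)-4-hydroperoxy-3-methoxycyclohex-2-en-1-one
Product: 16 (4R,6S)-6-allyl-4-(2-allyl-4,5-dimethoxyphenoxy)-3,4-dimethoxycyclohex-2-en-1-one, via aryloxy oxocarbenium ion 15 (not isolated)
Conditions: BF3·OEt2 (0.2 equiv), anhydrous MeOH–CH2Cl2, 3 Å MS, −40 to −10 °C; Et3N quench
Reagents that add atoms: methanol, CO
Why: Acid activation of the terminal peroxide oxygen makes water a leaving group, and the aryl ring shifts with C1' from C4 to the inner oxygen through a bridged, phenonium-like transition state to give aryloxy oxocarbenium ion 15, which methanol captures at C4; this is a Hock (Criegee-type) carbon-to-oxygen aryl shift interrupted by an alcohol instead of ending in hydrolysis. No ring is closed: the C1'–O and C4–OMe bonds are made and the C4–C1' bond is broken. The new C4 stereocentre is controlled by C6: in the twisted half-chair cation the allyl group is pseudo-equatorial and methanol should add axially, anti to the pseudo-axial C5–H and so trans to the allyl group, which leaves the aryloxy group cis to allyl, that is 4R,6S. The step needs aryl rather than C3 or C5 migration, which the electron-rich ring with its methoxy group para to C1' secures, and O–O rather than C4–O heterolysis, which is favoured because positive charge in the shift is spread into the aryl ring whereas a bare C4 cation is destabilised by the adjacent electron-poor enol-ether carbon. Low temperature, dry methanol and an early amine quench keep the addition under kinetic control and protect the mixed ketal from hydrolysis and from exchange of the aryloxy group.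

**Compound list**

1 | methyl eugenol (4-allyl-1,2-dimethoxybenzene) | C=CCc1ccc(OC)c(OC)c1 | starting material
2 | 1-allyl-2-bromo-4,5-dimethoxybenzene | C=CCc1cc(OC)c(OC)cc1Br | intermediate
3 | 2-methoxy-1,4-benzoquinone | COC1=CC(=O)C=CC1=O | starting material
4 | (2-allyl-4,5-dimethoxyphenyl)lithium | C=CCc1cc(OC)c(OC)cc1[Li] | intermediate
5 | lithium 1-(2-allyl-4,5-dimethoxyphenyl)-2-methoxy-4-oxocyclohexa-2,5-dien-1-olate (racemic) | C=CCc1cc(OC)c(OC)cc1C1(O[Li])C=CC(=O)C=C1OC | intermediate
6 | rac-4-(2-allyl-4,5-dimethoxyphenyl)-3-methoxy-4-(trimethylsilyloxy)cyclohexa-2,5-dien-1-one | C=CCc1cc(OC)c(OC)cc1C1(O[Si](C)(C)C)C=CC(=O)C=C1OC | intermediate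
7 | monovalent copper dienolate of 8 (Ph3P-ligated, racemic) | C=CCc1cc(OC)c(OC)cc1C1(O[Si](C)(C)C)CC=C(O[Cu])C=C1OC | intermediate
8 | rac-4-(2-allyl-4,5-dimethoxyphenyl)-3-methoxy-4-(trimethylsilyloxy)cyclohex-2-en-1-one | C=CCc1cc(OC)c(OC)cc1C1(O[Si](C)(C)C)CCC(=O)C=C1OC | intermediate
9 | allyl chloroformate | C=CCOC(Cl)=O | starting material
10 | sodium dienolate of 8 (racemic) | C=CCc1cc(OC)c(OC)cc1C1(O[Si](C)(C)C)CC=C(O[Na])C=C1OC | intermediate
11 | rac-allyl [4-(2-allyl-4,5-dimethoxyphenyl)-5-methoxy-4-(trimethylsilyloxy)cyclohexa-1,5-dien-1-yl] carbonate | C=CCOC(=O)OC1=CCC(O[Si](C)(C)C)(c2cc(OC)c(OC)cc2CC=C)C(OC)=C1 | intermediate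
12 | (6S)-6-allyl-4-(2-allyl-4,5-dimethoxyphenyl)-3-methoxy-4-(trimethylsilyloxy)cyclohex-2-en-1-one, both C4 epimers | C=CCc1cc(OC)c(OC)cc1C1(O[Si](C)(C)C)C[C@H](CC=C)C(=O)C=C1OC | intermediate
13 | (6S)-6-allyl-4-(2-allyl-4,5-dimethoxyphenyl)-4-hydroxy-3-methoxycyclohex-2-en-1-one, both C4 epimers | C=CCc1cc(OC)c(OC)cc1C1(O)C[C@H](CC=C)C(=O)C=C1OC | intermediate
14 | (6S)-6-allyl-4-(2-allyl-4,5-dimethoxyphenyl)-4-hydroperoxy-3-methoxycyclohex-2-en-1-one, both C4 epimers | C=CCc1cc(OC)c(OC)cc1C1(OO)C[C@H](CC=C)C(=O)C=C1OC | intermediate
15 | (S)-[5-allyl-2-methoxy-4-oxocyclohex-2-en-1-ylidene](2-allyl-4,5-dimethoxyphenyl)oxonium (aryloxy oxocarbenium ion) | C=CCc1cc(OC)c(OC)cc1[O+]=C1C[C@H](CC=C)C(=O)C=C1OC | intermediate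
16 | (4R,6S)-6-allyl-4-(2-allyl-4,5-dimethoxyphenoxy)-3,4-dimethoxycyclohex-2-en-1-one | C=CCc1cc(OC)c(OC)cc1O[C@]1(OC)C[C@H](CC=C)C(=O)C=C1OC | target

**Step count and risks**

Total steps: 7. Longest linear sequence: 7 steps (1 to 16).

Steps most likely to fail:

Step 7. The protonated hydroperoxide may break its C4–O bond instead of its O–O bond, after which proton loss from C5 and tautomerisation would aromatise the ring to a biaryl phenol. The water released may also collapse the oxocarbenium ion, the acid may exchange the aryloxy group of the product for methoxy, and methanol may add with low facial selectivity. The fallback sets out from 14 and runs the same aryl shift in the Criegee mode, with a carboxylate leaving group and no Brønsted acid. Trifluoroacetic anhydride and 2,6-lutidine in CH2Cl2 at −78 °C would give the per-trifluoroacetate F1. F1 should rearrange on slight warming, by aryl migration with loss of trifluoroacetate, to ion 15, which collapses to the trifluoroacetoxy aryloxy ketal F2. Addition of dry methanol to the cold, lutidine-buffered solution would solvolyse F2 through the same ion, and the route is rejoined at 16.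

Step 6. The C4 cation may lose a C5 proton and the resulting dienone would tautomerise irreversibly to a phenol. The aryl shift may also start in the aqueous acidic medium, where water rather than methanol captures the oxocarbenium ion and the ring is lost, and the enol ether may hydrolyse. The fallback sets out from 12 and avoids both aqueous acid and accumulation of the peroxide. Desilylation with AcOH–THF–H2O at 0 °C would give isolated 13. This is then treated in dry methanol–CH2Cl2 at −20 °C with anhydrous ethereal H2O2 and anhydrous TsOH. The tertiary methyl ether F3 forms reversibly from the C4 cation and serves as a reservoir, hydroperoxide 14 is only a transient species that rearranges in the same flask with methanol already present, and the route is rejoined at 16.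

Step 5. The racemic C4 centre, with its aryl and silyloxy groups, exerts its own facial bias on the enolate. In the mismatched C4 epimer the catalyst may be overridden, which would lower the enantiomeric purity at C6 that is carried into the target. The fallback sets out from 8 and replaces catalyst control by resolution. LiN(i-Pr)2 in THF at −78 °C would give the lithium dienolate F4, and allyl bromide would alkylate it at C6 (Stork–Danheiser-type alkylation) without stereocontrol. The two racemic diastereomers are separated on silica and each is resolved on a chiral stationary phase. The 6S isomers are compound 12. The 6R isomers F5 are epimerised at C6 with DBU, which turns each into its separable 6S diastereomer, and recycled. The route is rejoined at 12.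

**Further compounds**

F1 | step 7 | (6S)-6-allyl-4-(2-allyl-4,5-dimethoxyphenyl)-3-methoxy-4-(trifluoroacetylperoxy)cyclohex-2-en-1-one, both C4 epimers | C=CCc1cc(OC)c(OC)cc1C1(OOC(=O)C(F)(F)F)C[C@H](CC=C)C(=O)C=C1OC
F2 | step 7 | [(5S)-5-allyl-1-(2-allyl-4,5-dimethoxyphenoxy)-2-methoxy-4-oxocyclohex-2-en-1-yl] trifluoroacetate, either C1 epimer | C=CCc1cc(OC)c(OC)cc1OC1(OC(=O)C(F)(F)F)C[C@H](CC=C)C(=O)C=C1OC
F3 | step 6 | (6S)-6-allyl-4-(2-allyl-4,5-dimethoxyphenyl)-3,4-dimethoxycyclohex-2-en-1-one, both C4 epimers | C=CCc1cc(OC)c(OC)cc1C1(OC)C[C@H](CC=C)C(=O)C=C1OC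
F4 | step 5 | lithium dienolate of 8 (racemic) | C=CCc1cc(OC)c(OC)cc1C1(O[Si](C)(C)C)CC=C(O[Li])C=C1OC
F5 | step 5 | (6R)-6-allyl-4-(2-allyl-4,5-dimethoxyphenyl)-3-methoxy-4-(trimethylsilyloxy)cyclohex-2-en-1-one, both C4 epimers | C=CCc1cc(OC)c(OC)cc1C1(O[Si](C)(C)C)C[C@@H](CC=C)C(=O)C=C1OC
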